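**Retrosynthetic overview**
1. Target ⇒ C7 ester from a 7,8-diol plus (S)-3-methylpentanoic acid (made by asymmetric hydrogenation of an achiral allylic alcohol); the C3=C4–C5=C6 dienol ether and C11 come last, by Stille hydroxymethylation of the dienyl triflate of a C4 ketone.
2. C1 senecioate ⇒ lactol released from a temporary 1,8-cyclic carbonate; C5=C6 and the C7 oxygen ⇒ β,γ-epoxy ketone opening (E1cB) after selenoxide elimination.
3. C8 carbinol ⇒ selenium-induced cyclisation of a C1 tert-butyl carbonate onto C7=C8; C10 isovalerate ⇒ lipase-catalysed regioselective acylation of a primary/secondary diol.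
4. Cyclopentene ring ⇒ phosphine-catalysed [3+2] annulation of an allenoate onto an enantioenriched pyranone (sets C9/C5 anti to the C1 substituent).
5. Ring order: pyran ring first (Achmatowicz rearrangement of furfuryl alcohol, then dynamic kinetic asymmetric acylation sets C1), cyclopentene second, temporary carbonate ring third (opened again before the diene is made).

Convention: iridoid numbering (C1 acetal carbon, O2, C3, C4, C5 and C9 ring-fusion carbons, C6–C8, C10 on C8, C11 on C4); β = the face of H-9, α = the opposite face.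
Assumption: (S)-benzotetramisole is taken to give the (S)-carbonate in step 6; if the sense is the opposite, the (R)-catalyst is used instead.

**Step 1**
Reactants: 1 ethyl but-2-ynoate
Product: 2 ethyl (E)-3-methylpent-2-enoate
Conditions: Et2CuLi, THF, −78 °C; aq. NH4Cl
Reagents that add atoms: lithium diethylcuprate, [Li+].CC[Cu-]CC
Why: Syn-carbocupration of the acetylenic ester puts ethyl and copper cis, so protonation gives the (E)-enoate stereospecifically.

**Step 2**
Reactants: 2 ethyl (E)-3-methylpent-2-enoate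
Product: 3 (E)-3-methylpent-2-en-1-ol
Conditions: i-Bu2AlH, CH2Cl2, −78 → 0 °C; aq. potassium sodium tartrate
Reagents that add atoms: none
Why: 1,2-Reduction of the ester by the aluminium hydride gives the allylic alcohol without touching the alkene geometry.

**Step 3**
Reactants: 3 (E)-3-methylpent-2-en-1-ol
Product: 4 (S)-3-methylpentan-1-ol
Conditions: H2 (100 atm), Ru(OAc)2[(R)-BINAP] (0.5 mol %), MeOH, 20 °C
Reagents that add atoms: none
Why: Noyori hydroxyl-directed asymmetric hydrogenation of the (E)-allylic alcohol with the (R)-BINAP catalyst delivers H2 to the face that gives the 3S centre (the sense that turns geraniol into (S)-citronellol).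

**Step 4**
Reactants: 4 (S)-3-methylpentan-1-ol
Product: 6 (S)-3-methylpentanoic acid, via (S)-3-methylpentanal 5 (not isolated)
Conditions: TEMPO (cat.), NaOCl (cat.), NaClO2, MeCN–phosphate buffer (pH 6.7), 35 °C
Reagents that add atoms: sodium chlorite, [Na+].[O-]Cl=O
Why: Oxoammonium/chlorite oxidation takes the primary alcohol through the aldehyde to the acid under near-neutral conditions that do not touch the β-stereocentre.

**Step 5**
Reactants: 7 furfuryl alcohol
Product: 8 6-hydroxy-2H-pyran-3(6H)-one (racemic lactol)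
Conditions: NBS, NaHCO3, THF–H2O (4:1), 0 °C
Reagents that add atoms: water, O
Why: Achmatowicz oxidative ring expansion of the furylcarbinol gives the pyranone lactol.

**Step 6**
Reactants: 8 6-hydroxy-2H-pyran-3(6H)-one
Product: 9 tert-butyl [(2S)-5-oxo-5,6-dihydro-2H-pyran-2-yl] carbonate
Conditions: Boc2O, (S)-benzotetramisole [(S)-2-phenyl-2,3-dihydroimidazo[2,1-b][1,3]benzothiazole] (5 mol %), CHCl3, −20 °C
Reagents that add atoms: di-tert-butyl dicarbonate, CC(C)(C)OC(=O)OC(=O)OC(C)(C)C
Why: Dynamic kinetic asymmetric acylation: the lactol racemises by ring–chain tautomerism while the chiral acyl-transfer catalyst carbonates one enantiomer faster, which sets C1.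

**Step 7**
Reactants: 9 tert-butyl [(2S)-5-oxo-5,6-dihydro-2H-pyran-2-yl] carbonate; 10 ethyl buta-2,3-dienoate
Product: 11 cis-fused bicyclic keto ester (1β-OBoc, C4 ketone, C7=C8, CO2Et on C8; H-5 and H-9 β)
Conditions: PPh3 (10 mol %), toluene, 20 °C
Reagents that add atoms: none
Why: Phosphine-catalysed [3+2] annulation: the allenoate zwitterion adds through its ester-bearing carbon to C9 anti to the C1 carbonate and closes onto C5 on the same face, giving the cis ring fusion with C10 already on C8.

**Step 8**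
Reactants: 11 bicyclic keto ester
Product: 12 diol (1β-OBoc, 4α-OH, C7=C8, C10–OH)
Conditions: i-Bu2AlH (4.5 equiv), CH2Cl2, −78 °C; aq. potassium sodium tartrate
Reagents that add atoms: none
Why: The aluminium hydride reduces the ketone (hydride from the convex β-face) and the enoate (1,2) at −78 °C while the hindered tert-butyl carbonate survives; the C4 carbinol centre is removed again in step 10.

**Step 9**
Reactants: 12 diol
Product: 13 C10 isovalerate (1β-OBoc, 4α-OH, C7=C8)
Conditions: lipase (immobilised Candida antarctica lipase B), isovaleric anhydride (1.1 equiv), t-BuOMe, 25 °C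
Reagents that add atoms: 3-methylbutanoic anhydride, CC(C)CC(=O)OC(=O)CC(C)C
Why: Lipase-catalysed acyl transfer is selective for the primary allylic hydroxyl over the ring secondary hydroxyl and installs the C10 isovalerate under neutral conditions.

**Step 10**
Reactants: 13 C10 isovalerate
Product: 14 C4 ketone (1β-OBoc, C7=C8, C10 isovalerate)
Conditions: Dess–Martin periodinane, pyridine, CH2Cl2, 0 → 20 °C
Reagents that add atoms: none
Why: Dess–Martin oxidation of the remaining secondary alcohol regenerates the C4 ketone without affecting the carbonate, ester or alkene.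

**Step 11**
Reactants: 14 C4 ketone
Product: 15 1,8-cyclic carbonate with 7β-phenylseleno group (C8–O α, C10 β)
Conditions: PhSeCl (1.1 equiv), CH2Cl2, 4 Å sieves, −78 → 0 °C
Reagents that add atoms: benzeneselenenyl chloride, Cl[Se]c1ccccc1
Why: Selenium-induced cyclofunctionalisation (selenium analogue of iodocarbonate cyclisation): PhSe+ adds to C7=C8 from the convex β-face and the carbonyl oxygen of the C1 carbonate, which lies gauche to C8 and can reach only its α-face, opens anti at the tertiary carbon with loss of the tert-butyl group, fixing C8.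

**Step 12**
Reactants: 15 seleno carbonate
Product: 17 C6=C7 alkene carbonate, via selenoxide 16 (not isolated)
Conditions: 30% H2O2, NaHCO3, THF, 0 → 20 °C
Reagents that add atoms: none
Why: Selenoxide syn-elimination can only run toward C6 because C8 carries no hydrogen, and it proceeds without base strong enough to move the β,γ-alkene into conjugation.

**Step 13**
Reactants: 17 C6=C7 alkene carbonate
Product: 19 enone with 7β-hydroxyl (C4 ketone, C5=C6), via β-epoxy ketone 18 (not isolated)
Conditions: dimethyldioxirane (acetone), 0 °C; then Et3N, CH2Cl2, 20 °C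
Reagents that add atoms: dimethyldioxirane, CC1(C)OO1
Why: Epoxidation occurs on the convex β-face (anti to the allylic C8–O bond and the carbonate ring), and E1cB opening of the β,γ-epoxy ketone by the C5 enolate then gives the conjugated enone with the C7 oxygen retained β.

**Step 14**
Reactants: 19 7β-hydroxy enone
Product: 20 7β-triethylsilyl ether
Conditions: Et3SiCl, imidazole, DMF, 0 °C
Reagents that add atoms: chlorotriethylsilane, CC[Si](Cl)(CC)CC
Why: Silylation protects the secondary allylic alcohol as an ether that zerovalent palladium cannot ionise in step 19.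

**Step 15**
Reactants: 20 silyl ether carbonate
Product: 21 lactol (1-OH, β-anomer drawn, anomers equilibrate; free 8α-OH)
Conditions: Et3N, THF–H2O (3:1), 0 → 20 °C; pH 7 phosphate buffer
Reagents that add atoms: none
Why: Mild hydrolysis of the activated acetal-type cyclic carbonate: the hemiacetal oxygen leaves first and the remaining monoalkyl carbonate loses CO2 on neutralisation, while the primary ester and silyl ether are untouched.

**Step 16**
Reactants: 21 lactol
Product: 22 1β-senecioate (3-methylbut-2-enoate at C1)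
Conditions: 3-methylbut-2-enoic acid, DCC, DMAP (cat.), CH2Cl2, −20 → 0 °C
Reagents that add atoms: 3-methylbut-2-enoic acid, CC(C)=CC(=O)O
Why: Steglich esterification acylates the equatorial anomeric hydroxyl of the equilibrating lactol (trans to the C9–C8 bond, the less hindered and natural arrangement) and leaves the tertiary C8 hydroxyl untouched.

**Step 17**
Reactants: 22 1β-senecioate
Product: 23 7β,8α-bis(triethylsilyl) ether
Conditions: Et3SiOTf, 2,6-lutidine, CH2Cl2, −78 °C
Reagents that add atoms: triethylsilyl trifluoromethanesulfonate, CC[Si](CC)(CC)OS(=O)(=O)C(F)(F)F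
Why: Silyl triflate silylation caps the tertiary alcohol so that its alkoxide cannot take the C1 or C10 acyl group during enolate formation.

**Step 18**
Reactants: 23 bis-silyl ether enone
Product: 24 dienyl triflate (C3=C4–OTf, C5=C6)
Conditions: KN(SiMe3)2 (1.05 equiv), PhNTf2, THF, −78 °C
Reagents that add atoms: N-phenylbis(trifluoromethanesulfonimide), O=S(=O)(N(c1ccccc1)S(=O)(=O)C(F)(F)F)C(F)(F)F
Why: Kinetic deprotonation can only occur at the C3 methylene (C5 is sp2), and O-triflation of that enolate fixes the C3=C4 enol double bond.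

**Step 19**
Reactants: 24 dienyl triflate
Product: 25 C11 alcohol (C4–CH2OH)
Conditions: Bu3SnCH2OH, Pd(PPh3)4 (10 mol %), LiCl, THF, 60 °C
Reagents that add atoms: (tributylstannyl)methanol, CCCC[Sn](CCCC)(CCCC)CO
Why: Stille cross-coupling of the alkenyl triflate with the hydroxymethyl stannane installs C11, and no allylic ester is present for the palladium to ionise.

**Step 20**
Reactants: 25 C11 alcohol
Product: 26 C11 acetate
Conditions: Ac2O, pyridine, DMAP (cat.), CH2Cl2, 0 °C
Reagents that add atoms: acetic anhydride, CC(=O)OC(C)=O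
Why: Base-buffered acetylation of the primary allylic alcohol keeps the acid-labile dienol ether intact.

**Step 21**
Reactants: 26 C11 acetate
Product: 27 7β,8α-diol
Conditions: HF·pyridine, pyridine, THF, 0 °C
Reagents that add atoms: none
Why: Pyridine-buffered fluoride desilylation removes both silyl ethers without ionising the acyl acetal or the dienol ether.

**Step 22**
Reactants: 27 7β,8α-diol; 6 (S)-3-methylpentanoic acid
Product: 28 target CNP0297662.1
Conditions: EDC·HCl, DMAP, CH2Cl2, 0 °C
Reagents that add atoms: none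
Why: Carbodiimide (Steglich) esterification acylates the secondary allylic C7 hydroxyl, while the tertiary C8 hydroxyl does not react.

**Compound list**
1 | ethyl but-2-ynoate | CC#CC(=O)OCC | starting material
2 | ethyl (E)-3-methylpent-2-enoate | CC/C(C)=C/C(=O)OCC | intermediate
3 | (E)-3-methylpent-2-en-1-ol | CC/C(C)=C/CO | intermediate
4 | (S)-3-methylpentan-1-ol | CC[C@H](C)CCO | intermediate
5 | (S)-3-methylpentanal (not isolated) | CC[C@H](C)CC=O | intermediate
6 | (S)-3-methylpentanoic acid | CC[C@H](C)CC(=O)O | intermediate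
7 | furfuryl alcohol (furan-2-ylmethanol) | OCc1ccco1 | starting material
8 | 6-hydroxy-2H-pyran-3(6H)-one, racemic and configurationally labile | OC1OCC(=O)C=C1 | intermediate
9 | tert-butyl [(2S)-5-oxo-5,6-dihydro-2H-pyran-2-yl] carbonate | O=C1CO[C@@H](OC(=O)OC(C)(C)C)C=C1 | intermediate
10 | ethyl buta-2,3-dienoate | C=C=CC(=O)OCC | starting material
11 | cis-fused cyclopenta[c]pyran keto ester: 1β-OBoc, C4 ketone, C7=C8, CO2Et on C8, H-5β, H-9β | O=C1CO[C@@H](OC(=O)OC(C)(C)C)[C@@H]2C(C(=O)OCC)=CC[C@H]12 | intermediate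
12 | diol: 1β-OBoc, 4α-OH, C7=C8, C10–OH, H-5β, H-9β | O[C@@H]1CO[C@@H](OC(=O)OC(C)(C)C)[C@@H]2C(CO)=CC[C@H]12 | intermediate
13 | 10-O-isovaleryl derivative of 12 (4α-OH free) | O[C@@H]1CO[C@@H](OC(=O)OC(C)(C)C)[C@@H]2C(COC(=O)CC(C)C)=CC[C@H]12 | intermediate
14 | C4 ketone: 1β-OBoc, C7=C8, 10-O-isovaleryl | O=C1CO[C@@H](OC(=O)OC(C)(C)C)[C@@H]2C(COC(=O)CC(C)C)=CC[C@H]12 | intermediate
15 | tricyclic 1,8-cyclic carbonate: C8–O α, C10 β, 7β-SePh, C4 ketone, H-5β, H-9β | O=C1CO[C@H]2OC(=O)O[C@]3(COC(=O)CC(C)C)[C@@H]([Se]c4ccccc4)C[C@H]1[C@H]23 | intermediate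
16 | selenoxide of 15 (not isolated) | O=C1CO[C@H]2OC(=O)O[C@]3(COC(=O)CC(C)C)[C@@H]([Se](=O)c4ccccc4)C[C@H]1[C@H]23 | intermediate
17 | 1,8-cyclic carbonate with C6=C7 alkene, C4 ketone, H-5β | O=C1CO[C@H]2OC(=O)O[C@]3(COC(=O)CC(C)C)C=C[C@H]1[C@H]23 | intermediate
18 | 6β,7β-epoxide of 17 (not isolated) | O=C1CO[C@H]2OC(=O)O[C@]3(COC(=O)CC(C)C)[C@H]4O[C@H]4[C@H]1[C@H]23 | intermediate
19 | 1,8-cyclic carbonate enone: C4 ketone, C5=C6, 7β-OH | O=C1CO[C@H]2OC(=O)O[C@]3(COC(=O)CC(C)C)[C@@H](O)C=C1[C@H]23 | intermediate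
20 | 7β-O-triethylsilyl ether of 19 | O=C1CO[C@H]2OC(=O)O[C@]3(COC(=O)CC(C)C)[C@@H](O[Si](CC)(CC)CC)C=C1[C@H]23 | intermediate
21 | lactol: 1-OH (β-anomer drawn, anomers equilibrate), 8α-OH, 7β-OTES, 10-O-isovaleryl, C4 ketone, C5=C6 | CC[Si](CC)(CC)O[C@H]1C=C2C(=O)CO[C@@H](O)[C@@H]2[C@@]1(O)COC(=O)CC(C)C | intermediate
22 | 1β-O-(3-methylbut-2-enoyl) derivative of 21 | CC[Si](CC)(CC)O[C@H]1C=C2C(=O)CO[C@@H](OC(=O)C=C(C)C)[C@@H]2[C@@]1(O)COC(=O)CC(C)C | intermediate
23 | 8α-O-triethylsilyl ether of 22 (7β,8α-bis-OTES) | CC[Si](CC)(CC)O[C@H]1C=C2C(=O)CO[C@@H](OC(=O)C=C(C)C)[C@@H]2[C@@]1(O[Si](CC)(CC)CC)COC(=O)CC(C)C | intermediate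
24 | dienyl triflate: C3=C4(OTf), C5=C6 | CC[Si](CC)(CC)O[C@H]1C=C2C(OS(=O)(=O)C(F)(F)F)=CO[C@@H](OC(=O)C=C(C)C)[C@@H]2[C@@]1(O[Si](CC)(CC)CC)COC(=O)CC(C)C | intermediate
25 | C11 alcohol: C4–CH2OH on the C3=C4–C5=C6 dienol ether | CC[Si](CC)(CC)O[C@H]1C=C2C(CO)=CO[C@@H](OC(=O)C=C(C)C)[C@@H]2[C@@]1(O[Si](CC)(CC)CC)COC(=O)CC(C)C | intermediate
26 | 11-O-acetate of 25 | CC[Si](CC)(CC)O[C@H]1C=C2C(COC(C)=O)=CO[C@@H](OC(=O)C=C(C)C)[C@@H]2[C@@]1(O[Si](CC)(CC)CC)COC(=O)CC(C)C | intermediate
27 | 7β,8α-diol: 1β-O-senecioyl, 10-O-isovaleryl, 11-O-acetyl | O[C@H]1C=C2C(COC(C)=O)=CO[C@@H](OC(=O)C=C(C)C)[C@@H]2[C@@]1(O)COC(=O)CC(C)C | intermediate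
28 | CNP0297662.1: 7β-O-[(S)-3-methylpentanoyl], 8α-OH, 10-O-isovaleryl, 1β-O-senecioyl, 11-O-acetyl, H-9β | CC[C@H](C)CC(=O)O[C@H]1C=C2C(COC(C)=O)=CO[C@@H](OC(=O)C=C(C)C)[C@@H]2[C@@]1(O)COC(=O)CC(C)C | target

**Step count**
Total: 22 steps. Longest linear sequence: 18 steps (steps 5–22, from furfuryl alcohol); the acid branch is 4 steps (steps 1–4) and joins in step 22.

**Three steps most likely to fail, with fallbacks**

Step 11 (selenium-induced carbonate cyclisation). The C4 ketone oxygen or the C10 ester carbonyl may compete with the carbonate as the internal nucleophile, and the selenium variant of the carbonate cyclisation is less tested than the iodine one. The fallback sets out from 13 and returns at 17, using the classical iodocarbonate cyclisation with the C4 oxygen masked. Compound 13 is silylated (t-BuMe2SiCl, imidazole, DMF) to the 4α-O-tert-butyldimethylsilyl ether F1. IBr (CH2Cl2–toluene, −80 °C) then gives the 7β-iodo 1,8-cyclic carbonate F2. DBU (toluene, 80 °C) eliminates HI anti toward C6 to the C6=C7 alkene silyl ether F3. HF·pyridine frees the C4 alcohol F4, and Dess–Martin oxidation gives 17.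

Step 13 (facial selectivity of the epoxidation, and isomerisation of the β,γ-enone before it is epoxidised). The fallback sets out from 17 and returns at 19 and replaces epoxidation/E1cB by a Schenck ene reaction. Singlet oxygen (O2, tetraphenylporphyrin, visible light, CH2Cl2, −20 °C) can abstract only H-5, which lies on the β-face, so oxygen is delivered suprafacially to C7 on the β-face with the double bond moving to C5=C6. This gives the 7β-hydroperoxy enone carbonate F5, and PPh3 reduces it to 19.

Step 16 (acylation of the labile β-hydroxy lactol; the C1 configuration rests on substrate control). The fallback sets out from 21 and returns at 22 and fixes C1 by an inverting displacement instead. Cl3CCN with catalytic DBU (CH2Cl2, 0 °C) gives, under thermodynamic control, the axial 1α-trichloroacetimidate F6. 3-Methylbut-2-enoic acid (CH2Cl2, 20 °C, no promoter) then displaces it with inversion to give the 1β-ester 22.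

**Further compounds**
F1 | step 11 | 4α-O-tert-butyldimethylsilyl ether of 13 | CC(C)(C)[Si](C)(C)O[C@@H]1CO[C@@H](OC(=O)OC(C)(C)C)[C@@H]2C(COC(=O)CC(C)C)=CC[C@H]12
F2 | step 11 | 7β-iodo 1,8-cyclic carbonate with 4α-OTBS | CC(C)(C)[Si](C)(C)O[C@@H]1CO[C@H]2OC(=O)O[C@]3(COC(=O)CC(C)C)[C@@H](I)C[C@H]1[C@H]23
F3 | step 11 | C6=C7 alkene 1,8-cyclic carbonate with 4α-OTBS | CC(C)(C)[Si](C)(C)O[C@@H]1CO[C@H]2OC(=O)O[C@]3(COC(=O)CC(C)C)C=C[C@H]1[C@H]23
F4 | step 11 | C6=C7 alkene 1,8-cyclic carbonate with free 4α-OH | O[C@@H]1CO[C@H]2OC(=O)O[C@]3(COC(=O)CC(C)C)C=C[C@H]1[C@H]23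
F5 | step 13 | 7β-hydroperoxy enone 1,8-cyclic carbonate | O=C1CO[C@H]2OC(=O)O[C@]3(COC(=O)CC(C)C)[C@@H](OO)C=C1[C@H]23
F6 | step 16 | 1α-trichloroacetimidate of lactol 21 | CC[Si](CC)(CC)O[C@H]1C=C2C(=O)CO[C@H](OC(=N)C(Cl)(Cl)Cl)[C@@H]2[C@@]1(O)COC(=O)CC(C)C
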